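The data stem from a simulated flask on assumed constants; scatter was added.

8.46 % of the substrate charged: that is the spare reagent, meaning the reagent charge less the protic impurity, taken as a share of the substrate, for the lean flasks, Wednesday's and Friday's.

| setting | summer | autumn | noon | Tuesday's | Wednesday's | Monday's | Friday's |
|---|---|---|---|---|---|---|---|
| substrate | 0.39 M | 0.39 M | 0.39 M | 0.39 M | 0.39 M | 0.39 M | 0.39 M |
| reagent in the second phase | 0.17 M | 0.26 M | 0.47 M | 0.468 M | 0.150 M | 0.468 M | 0.150 M |
| protic impurity | 0.117 M | 0.117 M | 0.117 M | 0.117 M | 0.117 M | 0.117 M | 0.117 M |
| temperature | 90 °C | 112 °C | 90 °C | 120 °C | 120 °C | 80 °C | 80 °C |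
| remark | run made earlier | run made earlier | run made earlier |  |  |  |  |
| time |  |  |  | 20 h | 20 h | 20 h | 20 h |
| volume of the second phase over the first |  |  |  | 1.0 | 1.0 | 1.0 | 1.0 |

| summer: time / h | summer: target / % | autumn: time / h | autumn: target / % | noon: time / h | noon: target / % |
|---|---|---|---|---|---|
| 1.33 | 3 | 0.200 | 0 | 0.667 | 4 |
| 3.00 | 8 | 0.500 | 0 | 1.50 | 6 |
| 6.00 | 7 | 1.33 | 6 | 4.00 | 14 |
| 10.0 | 11 | 3.00 | 10 | 10.0 | 19 |

(standard deviation of a reading: 1.5 percentage points)

- percent here means substrate units held: one self-condensation product counts as two
- in the second phase: reagent in the second phase; everything else is in the first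
- charges count per volume of the first phase; a concentration in a rate is the amount of a species over the volume of its own phase; every rate counts per litre of the first phase
- what may be going on: reagent in the reaction phase <-> reagent in the second phase; substrate + reagent in the reaction phase -> target; reagent in the reaction phase + target -> over-reacted product; reagent in the reaction phase + protic impurity -> quenched reagent; 2 substrate -> self-condensation product
- the earlier runs hold the two phases in the same ratio of volumes as the flask asked about

* the flasks put in order of amount of target, in percent of the substrate charged, best first, at 20 h (Tuesday's / Wednesday's / Monday's / Friday's)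
* the same order at 1.0 h (Tuesday's / Wednesday's / Monday's / Friday's)
* the amount of target, in percent of the substrate charged of the flask you put first, at 20 h
* the amount of target, in percent of the substrate charged of the flask you put last, at 20 h

**Which reagent do you balance?** The one in the second phase, since in the lean flasks its charge of 0.150 M is smaller than the 0.39 M of substrate: there it is the limiting reagent.

**Write the balance.** Reagent charged equals reagent left in both phases, plus quenched reagent, plus target, plus two for each over-reacted product. Quenching spends reagent and makes no target. If the impurity is paid in full, the spare reagent is the ceiling on target in a lean flask.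

**And the rich flasks, Tuesday's and Monday's?** Their spare reagent is 90.0 %, far above the lean figure. Against that ceiling the noon run, with about the same charge, reads 19 % at 10.0 h, so target in the rich flasks must be judged by rates.

**Where is the weak spot?** In "paid in full". The summer run reads 11 % at 10.0 h against a spare reagent of its own of 13.6 %, which fits the ceiling but proves little, because no reading tells how much impurity stood.

**So what do you commit to?** Wednesday's, at 120 °C, I put at or under the ceiling, and that estimate takes its impurity as paid in full. Friday's, at 80 °C, is open: while its impurity stands, the subtraction does not bind it.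

The forecast differs on that second point. It gives Monday's > Tuesday's > Wednesday's > Friday's at 20 h, with 18 % first (range 14 % to 25 %) and 6.5 % last (range 4 % to 9 %), and Tuesday's > Monday's > Wednesday's > Friday's at 1.0 h. Its word on the lean pair is “The lean flasks cap near 7%, with Friday perhaps unfinished”.

The flasks give Monday's > Friday's > Wednesday's > Tuesday's at 20 h, with 22.2 % first and 0.636 % last, and Tuesday's > Wednesday's > Monday's > Friday's at 1.0 h.

    reagent in the reaction phase ⇌ reagent in the second phase, rate k1*([reagent in the reaction phase] - [reagent in the second phase]/K1) per volume of the first phase (partition coefficient = 0.912, kL = 1.21 h⁻¹)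
    substrate + reagent in the reaction phase → target (k = 0.170 M⁻¹ h⁻¹, Ea = 75.0 kJ mol⁻¹)
    reagent in the reaction phase + target → over-reacted product (k = 0.222 M⁻¹ h⁻¹, Ea = 88.0 kJ mol⁻¹)
    reagent in the reaction phase + protic impurity → quenched reagent (k = 0.887 M⁻¹ h⁻¹, Ea = 63.0 kJ mol⁻¹)
    2 substrate → self-condensation product (k = 0.0471 M⁻¹ h⁻¹, Ea = 103 kJ mol⁻¹)
    (constants at 80 °C)

Friday's target climbed from 6.92 % at 10.0 h to 9.42 % at 20 h, past the spare reagent of 8.46 %, while quenching ran beside it and 48.2 % of the impurity still stood; Wednesday's, with the same spare reagent, ended under it at 5.72 %, with 4.64 % of over-reacted product, 23.1 % of its impurity still standing and 0.510 % of its reagent left in the second phase. Tuesday's, with 90.0 % to spend, held 10.1 % of target at 1.0 h, but over-reacted product reached 32.3 % and self-condensation product 66.5 % by 20 h, when target stood at 0.636 %.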